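**Plan**

- Numbering: bicyclo[3.3.1]nonane locants of the target (C1, C5 bridgeheads; C9 bridging carbonyl; C8 gem-dimethyl carbon; ring A = C9, C1, C2, C3, C4, C5; ring B = C1, C8, C7, C6, C5, C9).
- Cuts, in retrosynthetic order: C3–aroyl; C7–CH2 side chain at its CH2–CH= bond (with H7); C5–prenyl; the C4 oxygen; then C5–C6; last C1–C8 and C1–prenyl.
- Enabling feature: with C5–C6 cut and C4 deoxygenated, ring A is a 2,2-disubstituted cyclohexane-1,3-dione whose carbonyls C2/C9 and α-methylenes C3/C5 are enantiotopic, and C6 is one terminus of a symmetric 2-substituted allyl unit carried by C8.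
- Forward: ring A is bought as cyclohexane-1,3-dione; C-prenylation, O-allylation and Claisen rearrangement (C1–C8) give the achiral dione; ring B is closed by C5–C6 formation; then C4 oxygenation, O-methylation, C5 prenylation, side-chain coupling, C3 aroylation, deprotection.
- Stereochemistry: C1 and C5 arise together in the palladium-catalysed desymmetrising ring closure (chiral ligand); C7 comes from exo-face hydroboration of the 7-methylidene group, which places the side chain endo.

Key step: step 6

Remark 1: the sense of induction in step 6 cannot be derived from precedent; whichever ligand antipode delivers the drawn series in a first experiment would be used.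
Remark 2: O-methylation of trione 12 is assumed to occur mainly at the less hindered C4 oxygen, and that regioisomer (13) is carried forward.

**Route**

Step 1
Reactants: 1 cyclohexane-1,3-dione; 2 prenyl bromide
Product: 3 2-(3-methylbut-2-en-1-yl)cyclohexane-1,3-dione
Conditions: KOH, H2O, 0 °C → rt; then acidify
Reagents that add atoms: none
Why: C-alkylation of the dione enolate (1,3-dicarbonyl alkylation) is favoured in water, where hydrogen bonding shields the enolate oxygens, and no stereocentre is formed.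

Step 2
Reactants: 4 diethyl 2-(propan-2-ylidene)propanedioate
Product: 5 2-(propan-2-ylidene)propane-1,3-diol
Conditions: i-Bu2AlH (excess), CH2Cl2, −78 → 0 °C; aqueous potassium sodium tartrate work-up
Reagents that add atoms: none
Why: Excess i-Bu2AlH reduces both esters by 1,2-addition (ester-to-alcohol reduction), conjugate reduction being disfavoured at the fully substituted β-carbon.

Step 3
Reactants: 5 2-(propan-2-ylidene)propane-1,3-diol
Product: 6 2-(hydroxymethyl)-3-methylbut-2-en-1-yl methyl carbonate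
Conditions: ClCO2Me (0.5 equiv), pyridine, CH2Cl2, −20 → 0 °C
Reagents that add atoms: methyl chloroformate, COC(Cl)=O
Why: Statistical mono-acylation of the symmetric diol with a sub-stoichiometric amount of chloroformate (carbonate formation) should give the monocarbonate with recovery of diol, and the carbonate is chosen because it should survive the thermal step and later ionise readily to a π-allyl complex.

Step 4
Reactants: 3 2-(3-methylbut-2-en-1-yl)cyclohexane-1,3-dione; 6 2-(hydroxymethyl)-3-methylbut-2-en-1-yl methyl carbonate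
Product: 7 3-{[2-({[methoxycarbonyl]oxy}methyl)-3-methylbut-2-en-1-yl]oxy}-2-(3-methylbut-2-en-1-yl)cyclohex-2-en-1-one
Conditions: PPh3, DIAD, THF, 0 °C → rt
Reagents that add atoms: none
Why: In this Mitsunobu reaction the acidic enol of the 1,3-dione is alkylated on oxygen by SN2 displacement at the activated primary allylic alcohol, which gives the allyl vinyl ether needed for the rearrangement and avoids direct C-alkylation with the wrong, linear connectivity.

Step 5
Reactants: 7 3-{[2-({[methoxycarbonyl]oxy}methyl)-3-methylbut-2-en-1-yl]oxy}-2-(3-methylbut-2-en-1-yl)cyclohex-2-en-1-one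
Product: 8 2-[3-({[methoxycarbonyl]oxy}methyl)-2-methylbut-3-en-2-yl]-2-(3-methylbut-2-en-1-yl)cyclohexane-1,3-dione (achiral)
Conditions: PhMe, 160 °C, sealed tube
Reagents that add atoms: none
Why: The thermal Claisen rearrangement ([3,3] shift through a chair transition state) moves the allyl group from oxygen to C1 with allylic transposition, forming the C1–C8 bond between two fully substituted carbons and unveiling the 1,1-disubstituted allylic carbonate, and the product is achiral so no stereochemical issue arises.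

Step 6
Reactants: 8 2-[3-({[methoxycarbonyl]oxy}methyl)-2-methylbut-3-en-2-yl]-2-(3-methylbut-2-en-1-yl)cyclohexane-1,3-dione
Product: 9 (1R,5R)-8,8-dimethyl-7-methylidene-1-(3-methylbut-2-en-1-yl)bicyclo[3.3.1]nonane-2,9-dione
Conditions: Pd2(dba)3·CHCl3 (2.5 mol%), N,N'-(trans-cyclohexane-1,2-diyl)bis[2-(diphenylphosphanyl)benzamide] (7.5 mol%, antipode giving the (1R,5R)-dione), 1,1,3,3-tetramethylguanidine (1 equiv), THF, 40 °C
Reagents that add atoms: none
Why: Proposed new method: zerovalent palladium ionises the allylic methyl carbonate with loss of CO2 to a 2-substituted π-allyl complex whose two CH2 termini are equivalent, methoxide and tetramethylguanidine reversibly enolise either ketone, and the α-carbon C5 of one enolate attacks terminus C6 anti to palladium to form C5–C6. The closest known reactions are the ring-closing stage of the palladium-catalysed α,α'-annulation of cyclohexanones with 2-methylidenepropane-1,3-diyl diesters, where a simple ketone α-carbon attacks a 2-substituted π-allyl under guanidine base to give a 7-methylidenebicyclo[3.3.1]nonan-9-one, and the enantioselective desymmetrising α-arylation of 2,2-disubstituted cyclohexane-1,3-diones; new here is the enantiotopic-group selection in the allylation. Ring B (C1, C8, C7, C6, C5, C9) closes in a 6-(enolendo) mode at an allyl terminus, with the central allyl carbon C7 inside the ring and the distal CH2 left as the exocyclic methylene, and the gem-dimethyl group at C8 favours the folded rotamer. C1 and C5 are created together under control of the chiral ligand, which decides whether C5 or its enantiotopic partner C3 reaches the allyl unit; the bridged product can only be cis-fused, so one decision fixes both centres as (1R,5R). The step needs enantiotopic-group selectivity and C- over O-alkylation: regiochemistry is settled by the symmetry of the allyl unit, and O-attack would give a cyclic allyl enol ether that zerovalent palladium can re-ionise, which should funnel material to the C-alkylated ketone.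

Step 7
Reactants: 9 (1R,5R)-8,8-dimethyl-7-methylidene-1-(3-methylbut-2-en-1-yl)bicyclo[3.3.1]nonane-2,9-dione
Product: 10 (1R,5S)-8,8-dimethyl-7-methylidene-1-(3-methylbut-2-en-1-yl)bicyclo[3.3.1]non-3-ene-2,9-dione
Conditions: IBX (2-iodoxybenzoic acid), DMSO/PhMe, 70 °C
Reagents that add atoms: none
Why: IBX dehydrogenation of a ketone to its enone can only involve C3, because C1 is quaternary and an enol towards C5 would be an anti-Bredt alkene, so desaturation is confined to C3–C4 (the C5 descriptor changes only through the priority rules).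

Step 8
Reactants: 10 (1R,5S)-8,8-dimethyl-7-methylidene-1-(3-methylbut-2-en-1-yl)bicyclo[3.3.1]non-3-ene-2,9-dione
Product: 11 (1S,3S,4S,5S)-3,4-epoxy-8,8-dimethyl-7-methylidene-1-(3-methylbut-2-en-1-yl)bicyclo[3.3.1]nonane-2,9-dione (epoxide oxygen on the exo face, away from ring B)
Conditions: t-BuOOH, DBU, CH2Cl2, 0 °C → rt
Reagents that add atoms: tert-butyl hydroperoxide, CC(C)(C)OO
Why: In this nucleophilic (Weitz–Scheffer-type) epoxidation the hydroperoxide anion adds to C4 of the enone and closes onto C3, leaving the electron-rich prenyl and methylidene groups untouched, with attack expected on the exo face although the epoxide configuration is erased in the next step.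

Step 9
Reactants: 11 (1S,3S,4S,5S)-3,4-epoxy-8,8-dimethyl-7-methylidene-1-(3-methylbut-2-en-1-yl)bicyclo[3.3.1]nonane-2,9-dione
Product: 12 (1R,5S)-8,8-dimethyl-7-methylidene-1-(3-methylbut-2-en-1-yl)bicyclo[3.3.1]nonane-2,4,9-trione (enolised across C2–C4)
Conditions: Pd(PPh3)4 (5 mol%), Ph2PCH2CH2PPh2 (5 mol%), PhMe, 100 °C
Reagents that add atoms: none
Why: In the known palladium-catalysed isomerisation of α,β-epoxy ketones to β-diketones, zerovalent palladium opens the C3–O bond to a palladium enolate alkoxide, and β-hydride elimination from C4 followed by reductive elimination delivers the C4 ketone, which is stabilised as the enol.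

Step 10
Reactants: 12 (1R,5S)-8,8-dimethyl-7-methylidene-1-(3-methylbut-2-en-1-yl)bicyclo[3.3.1]nonane-2,4,9-trione
Product: 13 (1R,5S)-4-methoxy-8,8-dimethyl-7-methylidene-1-(3-methylbut-2-en-1-yl)bicyclo[3.3.1]non-3-ene-2,9-dione
Conditions: Me2SO4, K2CO3, acetone, reflux
Reagents that add atoms: dimethyl sulfate, COS(=O)(=O)OC
Why: O-alkylation of the vinylogous acid (enolate methylation) should take place at the less hindered C4 oxygen, remote from quaternary C1, giving the vinylogous methyl ester that masks the acidic dione and leaves the bridgehead and C3 protons open to amide bases.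

Step 11
Reactants: 13 (1R,5S)-4-methoxy-8,8-dimethyl-7-methylidene-1-(3-methylbut-2-en-1-yl)bicyclo[3.3.1]non-3-ene-2,9-dione; 2 prenyl bromide
Product: 15 (1R,5S)-4-methoxy-8,8-dimethyl-7-methylidene-1,5-bis(3-methylbut-2-en-1-yl)bicyclo[3.3.1]non-3-ene-2,9-dione, via bridgehead C5-lithio enol ether 14 (not isolated)
Conditions: LiN(i-Pr)2, THF, −78 °C; then 2, −78 °C → rt
Reagents that add atoms: none
Why: In this bridgehead lithiation–alkylation the only bridgehead proton, at C5, is acidified by the C9 carbonyl and the adjacent vinylogous ester and should be removed in preference to the C3 vinyl proton, as known for methyl enol ethers of bicyclo[3.3.1]nonane-2,4,9-triones, and the pyramidal bridgehead anion can only be alkylated with retention, so the C5 configuration from step 6 is carried over.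

Step 12
Reactants: 16 5-bromo-2-methylpent-2-ene
Product: 17 6-methylhept-5-en-1-yne
Conditions: LiC≡CH·H2NCH2CH2NH2, DMSO, 10 °C → rt
Reagents that add atoms: lithium acetylide–ethylenediamine complex, [Li]C#C.NCCN
Why: Acetylide alkylation by SN2 displacement at the primary homoallylic bromide proceeds cleanly in DMSO.

Step 13
Reactants: 17 6-methylhept-5-en-1-yne
Product: 19 (1E)-1-iodo-2,6-dimethylhepta-1,5-diene, via alkenyl dimethylalane 18 (not isolated)
Conditions: AlMe3, Cp2ZrCl2 (zirconocene dichloride, cat.), CH2Cl2, 0 °C → rt; then I2, THF, −30 → 0 °C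
Reagents that add atoms: trimethylaluminium, C[Al](C)C; iodine, II
Why: The Negishi zirconium-catalysed carboalumination adds methyl and aluminium syn across the terminal alkyne with aluminium at the terminus, and iodinolysis with retention gives the E vinyl iodide.

Step 14
Reactants: 15 (1R,5S)-4-methoxy-8,8-dimethyl-7-methylidene-1,5-bis(3-methylbut-2-en-1-yl)bicyclo[3.3.1]non-3-ene-2,9-dione; 19 (1E)-1-iodo-2,6-dimethylhepta-1,5-diene
Product: 21 (1R,5S,7S)-7-[(2E)-3,7-dimethylocta-2,6-dien-1-yl]-4-methoxy-8,8-dimethyl-1,5-bis(3-methylbut-2-en-1-yl)bicyclo[3.3.1]non-3-ene-2,9-dione, via B-alkyl-9-BBN adduct 20 (not isolated)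
Conditions: 9-BBN dimer, THF, 0 → 50 °C; then 19, Pd(dppf)Cl2·CH2Cl2 (5 mol%), AsPh3, Cs2CO3, DMF/H2O, rt
Reagents that add atoms: none
Why: In this hydroboration and B-alkyl Suzuki–Miyaura coupling, 9-BBN should select the 1,1-disubstituted methylidene over the trisubstituted alkenes and the hindered or deactivated carbonyls, boron goes to the terminal carbon and hydrogen is delivered to C7 from the exo face (the endo face is blocked by ring A), which places the new CH2 group endo and sets C7 as S, and the coupling retains the E geometry of the vinyl iodide.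

Step 15
Reactants: 22 3-hydroxybenzoic acid
Product: 24 3-[(tert-butyldimethylsilyl)oxy]benzoic acid, via bis-silylated silyl ester 23 (not isolated)
Conditions: TBSCl (2.2 equiv), imidazole, DMF, rt; then AcOH/THF/H2O, rt
Reagents that add atoms: tert-butyldimethylsilyl chloride, CC(C)(C)[Si](C)(C)Cl
Why: Silylation of both phenol and acid followed by selective hydrolysis of the labile silyl ester (silyl protection) leaves the phenol as a silyl ether that tolerates the organolithium step and is removed by the final hydroxide treatment.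

Step 16
Reactants: 24 3-[(tert-butyldimethylsilyl)oxy]benzoic acid
Product: 25 3-[(tert-butyldimethylsilyl)oxy]benzoyl chloride
Conditions: (COCl)2, DMF (cat.), CH2Cl2, 0 °C → rt
Reagents that add atoms: oxalyl chloride, O=C(Cl)C(Cl)=O
Why: Acid chloride formation with oxalyl chloride under DMF catalysis (Vilsmeier-type activation) runs under conditions the aryl silyl ether should tolerate.

Step 17
Reactants: 21 (1R,5S,7S)-7-[(2E)-3,7-dimethylocta-2,6-dien-1-yl]-4-methoxy-8,8-dimethyl-1,5-bis(3-methylbut-2-en-1-yl)bicyclo[3.3.1]non-3-ene-2,9-dione; 25 3-[(tert-butyldimethylsilyl)oxy]benzoyl chloride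
Product: 27 (1S,5S,7S)-3-{3-[(tert-butyldimethylsilyl)oxy]benzoyl}-7-[(2E)-3,7-dimethylocta-2,6-dien-1-yl]-4-methoxy-8,8-dimethyl-1,5-bis(3-methylbut-2-en-1-yl)bicyclo[3.3.1]non-3-ene-2,9-dione, via C3-lithio enol ether 26 (not isolated)
Conditions: lithium 2,2,6,6-tetramethylpiperidide (from n-BuLi and 2,2,6,6-tetramethylpiperidine), THF, −78 °C; then 25, −78 °C
Reagents that add atoms: none
Why: In this vinylic lithiation–acylation the hindered amide base removes the C3 proton lying between the carbonyl and the methoxy-bearing carbon, and the vinyllithium is acylated by the aroyl chloride, as known for bridgehead-substituted enol ethers of this ring system (the C1 descriptor changes only through the priority rules).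

Step 18
Reactants: 27 (1S,5S,7S)-3-{3-[(tert-butyldimethylsilyl)oxy]benzoyl}-7-[(2E)-3,7-dimethylocta-2,6-dien-1-yl]-4-methoxy-8,8-dimethyl-1,5-bis(3-methylbut-2-en-1-yl)bicyclo[3.3.1]non-3-ene-2,9-dione
Product: 28 (1S,5S,7S)-7-[(2E)-3,7-dimethylocta-2,6-dien-1-yl]-4-hydroxy-3-(3-hydroxybenzoyl)-8,8-dimethyl-1,5-bis(3-methylbut-2-en-1-yl)bicyclo[3.3.1]non-3-ene-2,9-dione (CNP0290731.1)
Conditions: LiOH·H2O, 1,4-dioxane/H2O, 90 °C; then cold 1 M HCl to pH 3
Reagents that add atoms: lithium hydroxide, [Li+].[OH-]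
Why: Hydroxide adds to C4 of the doubly activated vinylogous ester and expels methoxide (addition–elimination) and also cleaves the aryl silyl ether, so one operation should liberate the enolised β-triketone and the phenol without exposing the prenyl groups to strong acid.

**Compound list**

1 | cyclohexane-1,3-dione | O=C1CCCC(=O)C1 | starting material
2 | prenyl bromide (1-bromo-3-methylbut-2-ene) | CC(C)=CCBr | starting material
3 | 2-(3-methylbut-2-en-1-yl)cyclohexane-1,3-dione | CC(C)=CCC1C(=O)CCCC1=O | intermediate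
4 | diethyl 2-(propan-2-ylidene)propanedioate | CCOC(=O)C(=C(C)C)C(=O)OCC | starting material
5 | 2-(propan-2-ylidene)propane-1,3-diol | CC(C)=C(CO)CO | intermediate
6 | 2-(hydroxymethyl)-3-methylbut-2-en-1-yl methyl carbonate | COC(=O)OCC(CO)=C(C)C | intermediate
7 | 3-{[2-({[methoxycarbonyl]oxy}methyl)-3-methylbut-2-en-1-yl]oxy}-2-(3-methylbut-2-en-1-yl)cyclohex-2-en-1-one | COC(=O)OCC(COC1=C(CC=C(C)C)C(=O)CCC1)=C(C)C | intermediate
8 | 2-[3-({[methoxycarbonyl]oxy}methyl)-2-methylbut-3-en-2-yl]-2-(3-methylbut-2-en-1-yl)cyclohexane-1,3-dione (achiral) | COC(=O)OCC(=C)C(C)(C)C1(CC=C(C)C)C(=O)CCCC1=O | intermediate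
9 | (1R,5R)-8,8-dimethyl-7-methylidene-1-(3-methylbut-2-en-1-yl)bicyclo[3.3.1]nonane-2,9-dione | C=C1C[C@@H]2C(=O)[C@@](CC=C(C)C)(C(=O)CC2)C1(C)C | intermediate
10 | (1R,5S)-8,8-dimethyl-7-methylidene-1-(3-methylbut-2-en-1-yl)bicyclo[3.3.1]non-3-ene-2,9-dione | C=C1C[C@@H]2C(=O)[C@@](CC=C(C)C)(C(=O)C=C2)C1(C)C | intermediate
11 | (1S,3S,4S,5S)-3,4-epoxy-8,8-dimethyl-7-methylidene-1-(3-methylbut-2-en-1-yl)bicyclo[3.3.1]nonane-2,9-dione (exo epoxide) | C=C1C[C@@H]2C(=O)[C@@](CC=C(C)C)(C(=O)[C@H]3O[C@@H]23)C1(C)C | intermediate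
12 | (1R,5S)-8,8-dimethyl-7-methylidene-1-(3-methylbut-2-en-1-yl)bicyclo[3.3.1]nonane-2,4,9-trione (drawn as triketone; enolised across C2–C4) | C=C1C[C@@H]2C(=O)[C@@](CC=C(C)C)(C(=O)CC2=O)C1(C)C | intermediate
13 | (1R,5S)-4-methoxy-8,8-dimethyl-7-methylidene-1-(3-methylbut-2-en-1-yl)bicyclo[3.3.1]non-3-ene-2,9-dione | C=C1C[C@@H]2C(=O)[C@@](CC=C(C)C)(C(=O)C=C2OC)C1(C)C | intermediate
14 | C5-lithio derivative of 13 (bridgehead organolithium, configuration retained) | C=C1C[C@]2([Li])C(=O)[C@@](CC=C(C)C)(C(=O)C=C2OC)C1(C)C | intermediate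
15 | (1R,5S)-4-methoxy-8,8-dimethyl-7-methylidene-1,5-bis(3-methylbut-2-en-1-yl)bicyclo[3.3.1]non-3-ene-2,9-dione | C=C1C[C@]2(CC=C(C)C)C(=O)[C@@](CC=C(C)C)(C(=O)C=C2OC)C1(C)C | intermediate
16 | 5-bromo-2-methylpent-2-ene | CC(C)=CCCBr | starting material
17 | 6-methylhept-5-en-1-yne | CC(C)=CCCC#C | intermediate
18 | [(1E)-2,6-dimethylhepta-1,5-dien-1-yl]dimethylalane | CC(C)=CCC/C(C)=C/[Al](C)C | intermediate
19 | (1E)-1-iodo-2,6-dimethylhepta-1,5-diene | CC(C)=CCC/C(C)=C/I | intermediate
20 | (1R,5S,7S)-7-[(9-borabicyclo[3.3.1]nonan-9-yl)methyl]-4-methoxy-8,8-dimethyl-1,5-bis(3-methylbut-2-en-1-yl)bicyclo[3.3.1]non-3-ene-2,9-dione (CH2B endo at C7) | C1CCC2CCCC1B2C[C@H]1C[C@]2(CC=C(C)C)C(=O)[C@@](CC=C(C)C)(C(=O)C=C2OC)C1(C)C | intermediate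
21 | (1R,5S,7S)-7-[(2E)-3,7-dimethylocta-2,6-dien-1-yl]-4-methoxy-8,8-dimethyl-1,5-bis(3-methylbut-2-en-1-yl)bicyclo[3.3.1]non-3-ene-2,9-dione (geranyl endo at C7) | CC(C)=CCC/C(C)=C/C[C@H]1C[C@]2(CC=C(C)C)C(=O)[C@@](CC=C(C)C)(C(=O)C=C2OC)C1(C)C | intermediate
22 | 3-hydroxybenzoic acid | OC(=O)c1cccc(O)c1 | starting material
23 | tert-butyldimethylsilyl 3-[(tert-butyldimethylsilyl)oxy]benzoate | CC(C)(C)[Si](C)(C)OC(=O)c1cccc(O[Si](C)(C)C(C)(C)C)c1 | intermediate
24 | 3-[(tert-butyldimethylsilyl)oxy]benzoic acid | CC(C)(C)[Si](C)(C)Oc1cccc(C(=O)O)c1 | intermediate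
25 | 3-[(tert-butyldimethylsilyl)oxy]benzoyl chloride | CC(C)(C)[Si](C)(C)Oc1cccc(C(Cl)=O)c1 | intermediate
26 | C3-lithio derivative of 21 (vinyllithium) | CC(C)=CCC/C(C)=C/C[C@H]1C[C@]2(CC=C(C)C)C(=O)[C@@](CC=C(C)C)(C(=O)C([Li])=C2OC)C1(C)C | intermediate
27 | (1S,5S,7S)-3-{3-[(tert-butyldimethylsilyl)oxy]benzoyl}-7-[(2E)-3,7-dimethylocta-2,6-dien-1-yl]-4-methoxy-8,8-dimethyl-1,5-bis(3-methylbut-2-en-1-yl)bicyclo[3.3.1]non-3-ene-2,9-dione | CC(C)=CCC/C(C)=C/C[C@H]1C[C@]2(CC=C(C)C)C(=O)[C@@](CC=C(C)C)(C(=O)C(C(=O)c3cccc(O[Si](C)(C)C(C)(C)C)c3)=C2OC)C1(C)C | intermediate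
28 | (1S,5S,7S)-7-[(2E)-3,7-dimethylocta-2,6-dien-1-yl]-4-hydroxy-3-(3-hydroxybenzoyl)-8,8-dimethyl-1,5-bis(3-methylbut-2-en-1-yl)bicyclo[3.3.1]non-3-ene-2,9-dione | CC(C)=CCC/C(C)=C/C[C@H]1C[C@]2(CC=C(C)C)C(=O)[C@@](CC=C(C)C)(C(=O)C(C(=O)c3cccc(O)c3)=C2O)C1(C)C | target

**Count**

Total: 18 steps. Longest linear sequence: 13 steps (steps 2–11, 14, 17, 18, from 4).

**Steps most likely to fail**

Step 6 (proposed new method). The chiral complex may discriminate poorly between the enantiotopic methylenes C3 and C5, or the π-allyl complex may be captured by methoxide or by an enolate oxygen instead of C5. The fallback uses known chemistry, sets out from 8 and returns at 9, and separates the desymmetrisation from the ring closure. Ruthenium-catalysed asymmetric transfer hydrogenation of the prochiral dione (RuCl(p-cymene)[(S,S)-TsDPEN] or its antipode, HCO2H/Et3N) should reduce the carbonyl destined to become C2 and give (2R,3S)-3-hydroxy-2-[3-({[methoxycarbonyl]oxy}methyl)-2-methylbut-3-en-2-yl]-2-(3-methylbut-2-en-1-yl)cyclohexan-1-one F1; the carbinol configuration is inconsequential. Silylation (Et3SiCl, imidazole) would give the triethylsilyl ether of that hydroxy ketone F2, in which only one ketone and one α-methylene (C5) remain. Ring closure with Pd(PPh3)4 and tetramethylguanidine, the known ketone α-allylation mode, would then give (1R,2S,5R)-8,8-dimethyl-7-methylidene-1-(3-methylbut-2-en-1-yl)-2-[(triethylsilyl)oxy]bicyclo[3.3.1]nonan-9-one F3. Tetrabutylammonium fluoride would release (1R,2S,5R)-2-hydroxy-8,8-dimethyl-7-methylidene-1-(3-methylbut-2-en-1-yl)bicyclo[3.3.1]nonan-9-one F4, and oxidation with 1,1,1-triacetoxy-1,1-dihydro-1,2-benziodoxol-3(1H)-one gives 9.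

Step 5. The [3,3] shift between two fully substituted carbons may be slow enough that loss of the allyl group (back to 3) or a [1,3] shift to the linear isomer takes over. The fallback sets out from 1 and 5 and returns at 8; it forms C1–C8 while C1 still carries hydrogen and quaternises C1 afterwards. Monosilylation of 5 (NaH, TBSCl) would give 2-({[tert-butyl(dimethyl)silyl]oxy}methyl)-3-methylbut-2-en-1-ol F5. Mitsunobu O-alkylation of 1 with it would give 3-{[2-({[tert-butyl(dimethyl)silyl]oxy}methyl)-3-methylbut-2-en-1-yl]oxy}cyclohex-2-en-1-one F6. Thermal Claisen rearrangement to the unsubstituted enol carbon, made irreversible by enolisation, would give 2-[3-({[tert-butyl(dimethyl)silyl]oxy}methyl)-2-methylbut-3-en-2-yl]cyclohexane-1,3-dione F7. Tsuji–Trost C-prenylation (methyl prenyl carbonate, Pd(PPh3)4, THF) would give 2-[3-({[tert-butyl(dimethyl)silyl]oxy}methyl)-2-methylbut-3-en-2-yl]-2-(3-methylbut-2-en-1-yl)cyclohexane-1,3-dione F8. Desilylation with tetrabutylammonium fluoride would give 2-[3-(hydroxymethyl)-2-methylbut-3-en-2-yl]-2-(3-methylbut-2-en-1-yl)cyclohexane-1,3-dione F9, and ClCO2Me/pyridine gives 8.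

Step 9. Backside approach of palladium to C3 is shielded by ring B, so oxidative addition may be slow and the epoxide may survive or open reductively instead of isomerising. The fallback sets out from enone 10 and returns at 12; it replaces the epoxide by a boron conjugate addition. Copper-catalysed β-borylation (B2pin2, CuCl, NaOt-Bu, bis[2-(diphenylphosphanyl)phenyl] ether, MeOH, THF) should give (1R,4R,5S)-8,8-dimethyl-7-methylidene-1-(3-methylbut-2-en-1-yl)-4-(4,4,5,5-tetramethyl-1,3,2-dioxaborolan-2-yl)bicyclo[3.3.1]nonane-2,9-dione F10. Oxidation with NaBO3·4H2O would give (1R,4R,5S)-4-hydroxy-8,8-dimethyl-7-methylidene-1-(3-methylbut-2-en-1-yl)bicyclo[3.3.1]nonane-2,9-dione F11, and oxidation with 1,1,1-triacetoxy-1,1-dihydro-1,2-benziodoxol-3(1H)-one gives trione 12.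

Further compounds
F1 | step 6 | (2R,3S)-3-hydroxy-2-[3-({[methoxycarbonyl]oxy}methyl)-2-methylbut-3-en-2-yl]-2-(3-methylbut-2-en-1-yl)cyclohexan-1-one | O=C1CCC[C@H](O)[C@@]1(CC=C(C)C)C(C)(C)C(=C)COC(=O)OC
F2 | step 6 | (2R,3S)-2-[3-({[methoxycarbonyl]oxy}methyl)-2-methylbut-3-en-2-yl]-2-(3-methylbut-2-en-1-yl)-3-[(triethylsilyl)oxy]cyclohexan-1-one | O=C1CCC[C@H](O[Si](CC)(CC)CC)[C@@]1(CC=C(C)C)C(C)(C)C(=C)COC(=O)OC
F3 | step 6 | (1R,2S,5R)-8,8-dimethyl-7-methylidene-1-(3-methylbut-2-en-1-yl)-2-[(triethylsilyl)oxy]bicyclo[3.3.1]nonan-9-one | C=C1C[C@@H]2C(=O)[C@@](CC=C(C)C)([C@@H](O[Si](CC)(CC)CC)CC2)C1(C)C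
F4 | step 6 | (1R,2S,5R)-2-hydroxy-8,8-dimethyl-7-methylidene-1-(3-methylbut-2-en-1-yl)bicyclo[3.3.1]nonan-9-one | C=C1C[C@@H]2C(=O)[C@@](CC=C(C)C)([C@@H](O)CC2)C1(C)C
F5 | step 5 | 2-({[tert-butyl(dimethyl)silyl]oxy}methyl)-3-methylbut-2-en-1-ol | CC(C)=C(CO)CO[Si](C)(C)C(C)(C)C
F6 | step 5 | 3-{[2-({[tert-butyl(dimethyl)silyl]oxy}methyl)-3-methylbut-2-en-1-yl]oxy}cyclohex-2-en-1-one | CC(C)=C(COC1=CC(=O)CCC1)CO[Si](C)(C)C(C)(C)C
F7 | step 5 | 2-[3-({[tert-butyl(dimethyl)silyl]oxy}methyl)-2-methylbut-3-en-2-yl]cyclohexane-1,3-dione | C=C(CO[Si](C)(C)C(C)(C)C)C(C)(C)C1C(=O)CCCC1=O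
F8 | step 5 | 2-[3-({[tert-butyl(dimethyl)silyl]oxy}methyl)-2-methylbut-3-en-2-yl]-2-(3-methylbut-2-en-1-yl)cyclohexane-1,3-dione | C=C(CO[Si](C)(C)C(C)(C)C)C(C)(C)C1(CC=C(C)C)C(=O)CCCC1=O
F9 | step 5 | 2-[3-(hydroxymethyl)-2-methylbut-3-en-2-yl]-2-(3-methylbut-2-en-1-yl)cyclohexane-1,3-dione | C=C(CO)C(C)(C)C1(CC=C(C)C)C(=O)CCCC1=O
F10 | step 9 | (1R,4R,5S)-8,8-dimethyl-7-methylidene-1-(3-methylbut-2-en-1-yl)-4-(4,4,5,5-tetramethyl-1,3,2-dioxaborolan-2-yl)bicyclo[3.3.1]nonane-2,9-dione | C=C1C[C@@H]2C(=O)[C@@](CC=C(C)C)(C(=O)C[C@H]2B3OC(C)(C)C(C)(C)O3)C1(C)C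
F11 | step 9 | (1R,4R,5S)-4-hydroxy-8,8-dimethyl-7-methylidene-1-(3-methylbut-2-en-1-yl)bicyclo[3.3.1]nonane-2,9-dione | C=C1C[C@@H]2C(=O)[C@@](CC=C(C)C)(C(=O)C[C@H]2O)C1(C)C
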